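The five-membered ring of the bicyclo[3.1.0]hexan-2-one is cut at C1–C2 (methylated ring-fusion carbon to ketone carbon) and C3–C4 (CH(CH3) to the side-chain-bearing CH). Step 11 makes both in one flask: iridium-catalysed olefin isomerisation–Claisen rearrangement of an O-allyl dienyl carbinol, then capture of the aldehyde by isopropenylmagnesium bromide. It exploits the γ,δ-unsaturated carbonyl pattern C2(=O)–C3–C4–C2'=C3' of ring and side chain: the [3,3] shift forges C3–C4, relays the carbinol configuration to C4 and delivers the (E)-C2'=C3' olefin; the Grignard carbon becomes C1. Ring-closing metathesis then closes the cyclopentenone, and a pyranone-stabilised sulfonium ylide adds the cyclopropane.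

Key step: step 11

Remark (numbering): C1–C6 follow bicyclo[3.1.0]hexan-2-one (C1 methylated ring-fusion carbon, C2 ring C=O, C3 CH(CH3), C4 CH bearing the side chain, C5 ring-fusion CH, C6 cyclopropane carbon with methyl and pyranone); C1'–C7' are the hept-2-en-2-yl side chain.
Remark (assumption): the C3 configuration of the target (trans to the C4 substituent) is taken to be the thermodynamically preferred one and is set by equilibration; C5' is a temporary carbinol centre that ends as the side-chain ketone.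

Step 1
Reactants: 1 methyl 2-methyl-3-oxopentanoate; 2 N-methoxy-N-methylpropanamide
Product: 3 methyl 2,4-dimethyl-3,5-dioxoheptanoate (diastereomer and enol mixture, inconsequential)
Conditions: NaH, THF, 0 °C; n-BuLi, 0 °C; 2, −78 → 0 °C; aq. HCl
Reagents that add atoms: none
Why: The β-keto ester dianion should be C-acylated at its γ-carbon by the Weinreb amide (Claisen-type acylation), the chelated tetrahedral intermediate preventing over-addition.

Step 2
Reactants: 3 methyl 2,4-dimethyl-3,5-dioxoheptanoate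
Product: 4 6-ethyl-4-hydroxy-3,5-dimethyl-2H-pyran-2-one
Conditions: DBU, toluene, 80 °C; aq. HCl
Reagents that add atoms: none
Why: Base-mediated lactonisation of the δ-enol oxygen onto the methyl ester (intramolecular acyl substitution) should give the 4-hydroxy-2-pyranone.

Step 3
Reactants: 4 6-ethyl-4-hydroxy-3,5-dimethyl-2H-pyran-2-one
Product: 5 2-ethyl-6-methoxy-3,5-dimethyl-4H-pyran-4-one
Conditions: MeOTf, CH2Cl2, rt; aq. NaHCO3
Reagents that add atoms: methyl trifluoromethanesulfonate, COS(=O)(=O)C(F)(F)F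
Why: Hard O-alkylation at the lactone carbonyl oxygen followed by proton loss should give the 2-methoxy-4-pyranone (γ-pyrone) rather than the 4-methoxy-2-pyranone.

Step 4
Reactants: 5 2-ethyl-6-methoxy-3,5-dimethyl-4H-pyran-4-one
Product: 6 2-(1-bromoethyl)-6-methoxy-3,5-dimethyl-4H-pyran-4-one (racemic)
Conditions: LiN(SiMe3)2, THF, −78 °C; NBS, −78 °C; dil. HCl
Reagents that add atoms: N-bromosuccinimide, BrN1C(=O)CCC1=O
Why: The vinylogously acidic CH2 of the ethyl group is deprotonated and the extended enolate should be brominated at that carbon (electrophilic α-halogenation), restoring the pyranone.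

Step 5
Reactants: 6 2-(1-bromoethyl)-6-methoxy-3,5-dimethyl-4H-pyran-4-one
Product: 7 1-[1-(6-methoxy-3,5-dimethyl-4-oxo-4H-pyran-2-yl)ethyl]thiolan-1-ium bromide (racemic)
Conditions: tetrahydrothiophene, acetone, rt
Reagents that add atoms: tetrahydrothiophene, C1CCSC1
Why: SN2 alkylation of the sulfide by the activated secondary bromide should give the sulfonium salt.

Step 6
Reactants: 8 (E)-but-2-enal; 9 2-(triphenyl-λ5-phosphanylidene)propanal
Product: 10 (2E,4E)-2-methylhexa-2,4-dienal
Conditions: CH2Cl2, rt → 40 °C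
Reagents that add atoms: none
Why: Wittig olefination with the formyl-stabilised ylide should give the (E)-trisubstituted enal and leave the existing (E)-olefin untouched.

Step 7
Reactants: 11 pentan-3-one; 10 (2E,4E)-2-methylhexa-2,4-dienal
Product: 12 (4R,5R,6E,8E)-5-hydroxy-4,6-dimethyldeca-6,8-dien-3-one
Conditions: (+)-Ipc2BOTf [from (−)-α-pinene], i-Pr2NEt, CH2Cl2, −78 °C; 10, −78 → −20 °C; H2O2, MeOH, pH 7 buffer
Reagents that add atoms: none
Why: Boron-mediated aldol: the (Z)-enolborinate reacts through a Zimmerman–Traxler chair to give the syn adduct, and the isopinocampheyl ligands are chosen to direct attack to the re face of the enal, which sets C5 (R, future C3') and C4 (R, future C4').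

Step 8
Reactants: 12 (4R,5R,6E,8E)-5-hydroxy-4,6-dimethyldeca-6,8-dien-3-one; 13 allyl bromide
Product: 14 (4R,5R,6E,8E)-4,6-dimethyl-5-(prop-2-en-1-yloxy)deca-6,8-dien-3-one
Conditions: Ag2O, 4 Å molecular sieves, Et2O, rt, dark
Reagents that add atoms: none
Why: Silver-oxide-mediated Williamson etherification works without a free alkoxide and should therefore avoid retro-aldol cleavage of the β-hydroxy ketone.

Step 9
Reactants: 14 (4R,5R,6E,8E)-4,6-dimethyl-5-(prop-2-en-1-yloxy)deca-6,8-dien-3-one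
Product: 15 (3S,4S,5R,6E,8E)-4,6-dimethyl-5-(prop-2-en-1-yloxy)deca-6,8-dien-3-ol
Conditions: LiBH(s-Bu)3, THF, −78 °C; H2O
Reagents that add atoms: none
Why: Felkin–Anh-controlled hydride reduction by the bulky borohydride should place the new hydroxyl anti to the adjacent methyl; this centre is inconsequential because it is re-oxidised in step 16.

Step 10
Reactants: 15 (3S,4S,5R,6E,8E)-4,6-dimethyl-5-(prop-2-en-1-yloxy)deca-6,8-dien-3-ol
Product: 16 tert-butyl{[(3S,4R,5R,6E,8E)-4,6-dimethyl-5-(prop-2-en-1-yloxy)deca-6,8-dien-3-yl]oxy}dimethylsilane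
Conditions: TBSOTf, 2,6-lutidine, CH2Cl2, −78 → 0 °C
Reagents that add atoms: tert-butyldimethylsilyl trifluoromethanesulfonate, CC(C)(C)[Si](C)(C)OS(=O)(=O)C(F)(F)F
Why: Silylation with the silyl triflate and a hindered base masks the alcohol that later becomes the side-chain ketone.

Step 11
Reactants: 16 tert-butyl{[(3S,4R,5R,6E,8E)-4,6-dimethyl-5-(prop-2-en-1-yloxy)deca-6,8-dien-3-yl]oxy}dimethylsilane; 17 isopropenylmagnesium bromide
Product: 20 (4R,5R,6E,8R,9S)-9-[(tert-butyldimethylsilyl)oxy]-2,4,6,8-tetramethyl-5-[(1E)-prop-1-en-1-yl]undeca-1,6-dien-3-ol (both C3 carbinol epimers), via propenyl ether 18 (not isolated), via aldehyde 19 (not isolated)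
Conditions: [IrCl(C8H14)2]2 (cat.), PCy3, NaBPh4, ClCH2CH2Cl–acetone, rt; PPh3, 80 °C; evaporation, THF, −78 °C, 17; aq. NH4Cl
Reagents that add atoms: none
Why: The cationic iridium phosphine catalyst moves the terminal double bond of the O-allyl group next to oxygen to give (E)-propenyl ether 18, which on warming undergoes a [3,3]-sigmatropic Claisen shift through a chair with the C4'-bearing substituent equatorial, so that C3–C4 forms suprafacially, the C2'=C3' olefin is born E and the (R)-carbinol centre is relayed to C4 (R); aldehyde 19 is then intercepted at −78 °C by 17 in a Grignard 1,2-addition that forms C1–C2. The closest known reaction type is the olefin isomerisation–Claisen rearrangement of di(allyl) ethers with in-flask organometallic capture of the 2,3-disubstituted pent-4-enal. No ring is closed in this step (the six-membered chair is only a transition state); the two new bonds are placed so that the five-membered ring closes in step 13. C4 is fixed by 1,3-chirality transfer, C3 by the E geometry of the enol ether (syn aldehyde, corrected to the 3,4-trans ketone by equilibration in step 14), and the carbinol carbon is left uncontrolled because it is oxidised in step 12. The step needs isomerisation of the monosubstituted allyl terminus only (the di- and trisubstituted diene olefins are too hindered to migrate), rearrangement through the proximal trisubstituted olefin, and addition to the aldehyde faster than its enolisation, which the low temperature and the absence of any other electrophile should secure.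

Step 12
Reactants: 20 (4R,5R,6E,8R,9S)-9-[(tert-butyldimethylsilyl)oxy]-2,4,6,8-tetramethyl-5-[(1E)-prop-1-en-1-yl]undeca-1,6-dien-3-ol
Product: 21 (4R,5R,6E,8R,9S)-9-[(tert-butyldimethylsilyl)oxy]-2,4,6,8-tetramethyl-5-[(1E)-prop-1-en-1-yl]undeca-1,6-dien-3-one
Conditions: Dess–Martin periodinane, NaHCO3, CH2Cl2, 0 °C → rt
Reagents that add atoms: none
Why: Dess–Martin oxidation of the allylic alcohol epimers under non-basic conditions should converge on one dienone without touching the α-stereocentre.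

Step 13
Reactants: 21 (4R,5R,6E,8R,9S)-9-[(tert-butyldimethylsilyl)oxy]-2,4,6,8-tetramethyl-5-[(1E)-prop-1-en-1-yl]undeca-1,6-dien-3-one
Product: 22 (4R,5R)-4-[(2E,4R,5S)-5-[(tert-butyldimethylsilyl)oxy]-4-methylhept-2-en-2-yl]-2,5-dimethylcyclopent-2-en-1-one
Conditions: second-generation Hoveyda–Grubbs catalyst (cat.), toluene, 60 °C
Reagents that add atoms: none
Why: Ring-closing olefin metathesis: the ruthenium carbene should load on the disubstituted propenyl olefin and close onto the isopropenyl ketone (five-membered ring, propene lost), the trisubstituted side-chain olefin being too hindered to take part.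

Step 14
Reactants: 22 (4R,5R)-4-[(2E,4R,5S)-5-[(tert-butyldimethylsilyl)oxy]-4-methylhept-2-en-2-yl]-2,5-dimethylcyclopent-2-en-1-one; 7 1-[1-(6-methoxy-3,5-dimethyl-4-oxo-4H-pyran-2-yl)ethyl]thiolan-1-ium bromide
Product: 25 (1S,3S,4R,5S,6S)-4-[(2E,4R,5S)-5-[(tert-butyldimethylsilyl)oxy]-4-methylhept-2-en-2-yl]-6-(6-methoxy-3,5-dimethyl-4-oxo-4H-pyran-2-yl)-1,3,6-trimethylbicyclo[3.1.0]hexan-2-one, via sulfonium ylide 23 (not isolated), via C3-epimeric ketone 24 (not isolated)
Conditions: 7, LiN(SiMe3)2, THF, −78 °C; 22, −78 → 0 °C; DBU, rt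
Reagents that add atoms: none
Why: Corey–Chaykovsky-type cyclopropanation (Michael-initiated ring closure): the stabilised ylide should add to the enone β-carbon (future C5) anti to the C4 substituent, the enolate carbon (future C1) then displaces tetrahydrothiophene in a 3-exo-tet closure with the bulky pyranone exo, which sets C1, C5 and C6, and DBU equilibrates C3 to the more stable 3,4-trans ketone.

Step 15
Reactants: 25 the silyl ether from step 14
Product: 26 (1S,3S,4R,5S,6S)-4-[(2E,4R,5S)-5-hydroxy-4-methylhept-2-en-2-yl]-6-(6-methoxy-3,5-dimethyl-4-oxo-4H-pyran-2-yl)-1,3,6-trimethylbicyclo[3.1.0]hexan-2-one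
Conditions: HF·pyridine, pyridine, THF, 0 °C → rt
Reagents that add atoms: none
Why: Fluoride-mediated desilylation under buffered, weakly acidic conditions should leave the epimerisable C3 centre and the cyclopropyl ketone intact.

Step 16
Reactants: 26 the alcohol from step 15
Product: 27 (1S,3S,4R,5S,6S)-6-(6-methoxy-3,5-dimethyl-4-oxo-4H-pyran-2-yl)-1,3,6-trimethyl-4-[(2E,4R)-4-methyl-5-oxohept-2-en-2-yl]bicyclo[3.1.0]hexan-2-one (CNP0216193.1)
Conditions: Dess–Martin periodinane, NaHCO3, CH2Cl2, 0 °C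
Reagents that add atoms: none
Why: Buffered Dess–Martin oxidation should give the β,γ-unsaturated ketone without epimerising C4' or moving the olefin into conjugation.

Compound list
1 | methyl 2-methyl-3-oxopentanoate | CCC(=O)C(C)C(=O)OC | starting material
2 | N-methoxy-N-methylpropanamide | CCC(=O)N(C)OC | starting material
3 | methyl 2,4-dimethyl-3,5-dioxoheptanoate | CCC(=O)C(C)C(=O)C(C)C(=O)OC | intermediate
4 | 6-ethyl-4-hydroxy-3,5-dimethyl-2H-pyran-2-one | CCc1oc(=O)c(C)c(O)c1C | intermediate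
5 | 2-ethyl-6-methoxy-3,5-dimethyl-4H-pyran-4-one | CCc1oc(OC)c(C)c(=O)c1C | intermediate
6 | 2-(1-bromoethyl)-6-methoxy-3,5-dimethyl-4H-pyran-4-one (racemic) | CC(Br)c1oc(OC)c(C)c(=O)c1C | intermediate
7 | 1-[1-(6-methoxy-3,5-dimethyl-4-oxo-4H-pyran-2-yl)ethyl]thiolan-1-ium bromide (racemic) | CC([S+]1CCCC1)c1oc(OC)c(C)c(=O)c1C.[Br-] | intermediate
8 | (E)-but-2-enal | C/C=C/C=O | starting material
9 | 2-(triphenyl-λ5-phosphanylidene)propanal | CC(C=O)=P(c1ccccc1)(c1ccccc1)c1ccccc1 | starting material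
10 | (2E,4E)-2-methylhexa-2,4-dienal | C/C=C/C=C(\C)C=O | intermediate
11 | pentan-3-one | CCC(=O)CC | starting material
12 | (4R,5R,6E,8E)-5-hydroxy-4,6-dimethyldeca-6,8-dien-3-one | CCC(=O)[C@H](C)[C@@H](O)/C(C)=C/C=C/C | intermediate
13 | allyl bromide | C=CCBr | starting material
14 | (4R,5R,6E,8E)-4,6-dimethyl-5-(prop-2-en-1-yloxy)deca-6,8-dien-3-one | CCC(=O)[C@H](C)[C@@H](OCC=C)/C(C)=C/C=C/C | intermediate
15 | (3S,4S,5R,6E,8E)-4,6-dimethyl-5-(prop-2-en-1-yloxy)deca-6,8-dien-3-ol | CC[C@H](O)[C@H](C)[C@@H](OCC=C)/C(C)=C/C=C/C | intermediate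
16 | tert-butyl{[(3S,4R,5R,6E,8E)-4,6-dimethyl-5-(prop-2-en-1-yloxy)deca-6,8-dien-3-yl]oxy}dimethylsilane | CC[C@H](O[Si](C)(C)C(C)(C)C)[C@H](C)[C@@H](OCC=C)/C(C)=C/C=C/C | intermediate
17 | isopropenylmagnesium bromide | CC(=C)[Mg]Br | starting material
18 | tert-butyl{[(3S,4R,5R,6E,8E)-4,6-dimethyl-5-{[(1E)-prop-1-en-1-yl]oxy}deca-6,8-dien-3-yl]oxy}dimethylsilane (not isolated) | CC[C@H](O[Si](C)(C)C(C)(C)C)[C@H](C)[C@@H](O/C=C/C)/C(C)=C/C=C/C | intermediate
19 | (2R,3R,4E,6R,7S)-7-[(tert-butyldimethylsilyl)oxy]-2,4,6-trimethyl-3-[(1E)-prop-1-en-1-yl]non-4-enal (not isolated) | CC[C@H](O[Si](C)(C)C(C)(C)C)[C@H](C)/C=C(\C)[C@@H]([C@@H](C)C=O)/C=C/C | intermediate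
20 | (4R,5R,6E,8R,9S)-9-[(tert-butyldimethylsilyl)oxy]-2,4,6,8-tetramethyl-5-[(1E)-prop-1-en-1-yl]undeca-1,6-dien-3-ol (C3 epimers) | CC[C@H](O[Si](C)(C)C(C)(C)C)[C@H](C)/C=C(\C)[C@@H]([C@@H](C)C(O)C(C)=C)/C=C/C | intermediate
21 | (4R,5R,6E,8R,9S)-9-[(tert-butyldimethylsilyl)oxy]-2,4,6,8-tetramethyl-5-[(1E)-prop-1-en-1-yl]undeca-1,6-dien-3-one | CC[C@H](O[Si](C)(C)C(C)(C)C)[C@H](C)/C=C(\C)[C@@H]([C@@H](C)C(=O)C(C)=C)/C=C/C | intermediate
22 | (4R,5R)-4-[(2E,4R,5S)-5-[(tert-butyldimethylsilyl)oxy]-4-methylhept-2-en-2-yl]-2,5-dimethylcyclopent-2-en-1-one | CC[C@H](O[Si](C)(C)C(C)(C)C)[C@H](C)/C=C(\C)[C@@H]1C=C(C)C(=O)[C@@H]1C | intermediate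
23 | 1-(6-methoxy-3,5-dimethyl-4-oxo-4H-pyran-2-yl)ethylide of thiolan-1-ium (sulfonium ylide, not isolated) | C[C-]([S+]1CCCC1)c1oc(OC)c(C)c(=O)c1C | intermediate
24 | (1S,3R,4R,5S,6S)-epimer of 25 at C3 (not isolated) | CC[C@H](O[Si](C)(C)C(C)(C)C)[C@H](C)/C=C(\C)[C@H]1[C@@H](C)C(=O)[C@@]2(C)[C@@H]1[C@]2(C)c1oc(OC)c(C)c(=O)c1C | intermediate
25 | (1S,3S,4R,5S,6S)-4-[(2E,4R,5S)-5-[(tert-butyldimethylsilyl)oxy]-4-methylhept-2-en-2-yl]-6-(6-methoxy-3,5-dimethyl-4-oxo-4H-pyran-2-yl)-1,3,6-trimethylbicyclo[3.1.0]hexan-2-one | CC[C@H](O[Si](C)(C)C(C)(C)C)[C@H](C)/C=C(\C)[C@H]1[C@H](C)C(=O)[C@@]2(C)[C@@H]1[C@]2(C)c1oc(OC)c(C)c(=O)c1C | intermediate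
26 | (1S,3S,4R,5S,6S)-4-[(2E,4R,5S)-5-hydroxy-4-methylhept-2-en-2-yl]-6-(6-methoxy-3,5-dimethyl-4-oxo-4H-pyran-2-yl)-1,3,6-trimethylbicyclo[3.1.0]hexan-2-one | CC[C@H](O)[C@H](C)/C=C(\C)[C@H]1[C@H](C)C(=O)[C@@]2(C)[C@@H]1[C@]2(C)c1oc(OC)c(C)c(=O)c1C | intermediate
27 | (1S,3S,4R,5S,6S)-6-(6-methoxy-3,5-dimethyl-4-oxo-4H-pyran-2-yl)-1,3,6-trimethyl-4-[(2E,4R)-4-methyl-5-oxohept-2-en-2-yl]bicyclo[3.1.0]hexan-2-one | CCC(=O)[C@H](C)/C=C(\C)[C@H]1[C@H](C)C(=O)[C@@]2(C)[C@@H]1[C@]2(C)c1oc(OC)c(C)c(=O)c1C | target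

Total step count: 16. Longest linear sequence: 11 steps (steps 6–16, from 8 and 9 to 27); the pyranone arm (steps 1–5) joins at step 14.

Steps most likely to fail

1. Step 11 (key step). The diene may tie up the iridium catalyst so that isomerisation stalls, and aldehyde 19 may enolise during the Grignard capture, eroding C3 and C4 or leaving the capture incomplete. The fallback decouples the two bond formations; it sets out from 16 and comes back at 20. The isomerisation–Claisen sequence is run as before, but the aldehyde is reduced in the flask with NaBH4 to (2R,3R,4E,6R,7S)-7-[(tert-butyldimethylsilyl)oxy]-2,4,6-trimethyl-3-[(1E)-prop-1-en-1-yl]non-4-en-1-ol F1, which can be purified. Dess–Martin oxidation regenerates 19, and the weakly basic organocerium reagent made from 17 and CeCl3 is added at −78 °C to give 20.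

2. Step 14. The hindered tertiary ylide may add too slowly to the α-methyl enone, the base may move the enone double bond by γ-deprotonation at C4, and the methyl/pyranone orientation at C6 may be poorly controlled. The fallback replaces the ylide by a diazoalkane cycloaddition; it sets out from 6 and 22 and comes back at 25. Bromide 6 is oxidised (DMSO, NaHCO3, Kornblum oxidation) to 2-acetyl-6-methoxy-3,5-dimethyl-4H-pyran-4-one F2, which is condensed with TsNHNH2 to N'-[1-(6-methoxy-3,5-dimethyl-4-oxo-4H-pyran-2-yl)ethylidene]-4-methylbenzenesulfonohydrazide F3. Its sodium salt (NaH) is warmed with 22 (BnEt3NCl, dioxane, 40 °C) so that 2-(1-diazoethyl)-6-methoxy-3,5-dimethyl-4H-pyran-4-one F4 forms in the flask (Bamford–Stevens) and adds to the enone in a 1,3-dipolar cycloaddition, anti to the C4 substituent, to give the fused 1-pyrazoline F5. Irradiation at 350 nm extrudes dinitrogen with retention to give 24, and DBU equilibrates it to 25.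

3. Step 8. Etherification of the hindered dienylic alcohol may be sluggish, with retro-aldol cleavage or β-elimination of the β-hydroxy ketone taking over. The fallback reorders reduction and etherification so that a normal Williamson reaction can be used; it sets out from 12 and comes back at 16. Evans–Tishchenko reduction (SmI2 cat., CH3CHO, THF, −10 °C) gives the anti-1,3-diol monoester (3S,4S,5R,6E,8E)-3-hydroxy-4,6-dimethyldeca-6,8-dien-5-yl acetate F6. Silylation (TBSOTf, 2,6-lutidine) gives (3S,4R,5R,6E,8E)-3-[(tert-butyldimethylsilyl)oxy]-4,6-dimethyldeca-6,8-dien-5-yl acetate F7, and K2CO3 in MeOH frees (3S,4R,5R,6E,8E)-3-[(tert-butyldimethylsilyl)oxy]-4,6-dimethyldeca-6,8-dien-5-ol F8. NaH and 13 in THF–DMF at 0 °C then give 16.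

Further compounds
F1 | step 11 | (2R,3R,4E,6R,7S)-7-[(tert-butyldimethylsilyl)oxy]-2,4,6-trimethyl-3-[(1E)-prop-1-en-1-yl]non-4-en-1-ol | CC[C@H](O[Si](C)(C)C(C)(C)C)[C@H](C)/C=C(\C)[C@@H]([C@@H](C)CO)/C=C/C
F2 | step 14 | 2-acetyl-6-methoxy-3,5-dimethyl-4H-pyran-4-one | CC(=O)c1oc(OC)c(C)c(=O)c1C
F3 | step 14 | N'-[1-(6-methoxy-3,5-dimethyl-4-oxo-4H-pyran-2-yl)ethylidene]-4-methylbenzenesulfonohydrazide | CC(=NNS(=O)(=O)c1ccc(C)cc1)c1oc(OC)c(C)c(=O)c1C
F4 | step 14 | 2-(1-diazoethyl)-6-methoxy-3,5-dimethyl-4H-pyran-4-one | CC(=[N+]=[N-])c1oc(OC)c(C)c(=O)c1C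
F5 | step 14 | fused 1-pyrazoline from F4 and 22 (2,3-diazabicyclo[3.3.0]oct-2-en-8-one core, pyranone exo) | CC[C@H](O[Si](C)(C)C(C)(C)C)[C@H](C)/C=C(\C)[C@H]1[C@@H](C)C(=O)[C@@]2(C)[C@@H]1[C@](C)(c1oc(OC)c(C)c(=O)c1C)N=N2
F6 | step 8 | (3S,4S,5R,6E,8E)-3-hydroxy-4,6-dimethyldeca-6,8-dien-5-yl acetate | CC[C@H](O)[C@H](C)[C@@H](OC(C)=O)/C(C)=C/C=C/C
F7 | step 8 | (3S,4R,5R,6E,8E)-3-[(tert-butyldimethylsilyl)oxy]-4,6-dimethyldeca-6,8-dien-5-yl acetate | CC[C@H](O[Si](C)(C)C(C)(C)C)[C@H](C)[C@@H](OC(C)=O)/C(C)=C/C=C/C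
F8 | step 8 | (3S,4R,5R,6E,8E)-3-[(tert-butyldimethylsilyl)oxy]-4,6-dimethyldeca-6,8-dien-5-ol | CC[C@H](O[Si](C)(C)C(C)(C)C)[C@H](C)[C@@H](O)/C(C)=C/C=C/C
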